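**Retrosynthetic overview**

1. Feature: rings A and B are cis-fused (H5 and the C20 methyl on quaternary C10 lie on one face), and the chain C3–C4–C5–C10–C9–C8 with C17, C18 and C20 is the carbon skeleton of 2,6-bis(hydroxymethyl)-p-cresol. Closing C3–C8 gives a cresol-derived bicycle; reopening it by a [3,3] shift gives the cis-decalin.
2. Butenolide last: C12–C13 by alkylation of 3-(phenylthio)butyrolactone with a C12 iodide, then sulfoxide elimination.
3. C9–C11 and the C8=C17 methylene: Johnson–Claisen rearrangement from the C17 allylic alcohol on the convex face, with ring A held by an O3/O18/O19 orthoacetate cage; the C3 alcohol comes from a dissolving-metal reduction.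
4. Ring A (C1–C10 bond, cis fusion): anionic oxy-Cope rearrangement of a 2-vinylbicyclo[2.2.2]oct-5-en-2-ol with cleavage of C3–C8.
5. Ring B first (C5–C6 and C7–C8 bonds): Wessely dearomatisation of the cresol, Diels–Alder reaction with phenyl vinyl sulfone, reductive loss of OAc and SO2Ph, C19 added by ketone enolate alkylation (phenoxides are O-alkylated by chloromethyl ethers), then resolution. Ring order: B, then A, then the lactone ring is attached intact.

Key step: step 8

Assumption: decalin compounds carry labdane numbers (C1–C10 rings, C11/C12 chain, C13–C16 lactone, C17 on C8, C18/C19 on C4, C20 on C10). Bicyclic compounds carry bicyclo[2.2.2]octane locants, where bicyclo C1/C2/C3/C4/C5/C6/C7/C8 become labdane C8/C3/C4/C5/C10/C9/C7/C6. Racemic compounds 5–12 are drawn as the enantiomer that is carried on.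

**Route**

Step 1
Reactants: 1 2,6-bis(hydroxymethyl)-4-methylphenol; 2 benzyl alcohol
Product: 3 2,6-bis[(benzyloxy)methyl]-4-methylphenol
Conditions: BnOH (20 equiv), TsOH·H2O (2 mol %), 60 °C
Reagents that add atoms: benzyl alcohol, OCc1ccccc1
Why: Acid-catalysed etherification of o-hydroxybenzyl alcohols (via the o-quinone methide or benzylic cation) should convert both CH2OH groups into benzyl ethers while the phenol OH stays free; no stereocentre is formed.

Step 2
Reactants: 3 2,6-bis[(benzyloxy)methyl]-4-methylphenol; 4 lead tetraacetate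
Product: 5 rac-6-acetoxy-2,6-bis[(benzyloxy)methyl]-4-methylcyclohexa-2,4-dien-1-one
Conditions: Pb(OAc)4, AcOH/CH2Cl2, 0 °C → rt
Reagents that add atoms: lead tetraacetate, CC(=O)O[Pb](OC(C)=O)(OC(C)=O)OC(C)=O
Why: Wessely acetoxylation delivers acetate from the aryloxy–Pb(IV) species to one of the two equivalent ortho carbons, giving the o-quinol acetate in which OAc is a removable blocking group on the future C4; the new centre is racemic and is erased in steps 4 and 5.

Step 3
Reactants: 5 rac-6-acetoxy-2,6-bis[(benzyloxy)methyl]-4-methylcyclohexa-2,4-dien-1-one; 6 phenyl vinyl sulfone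
Product: 7 rac-3-acetoxy-1,3-bis[(benzyloxy)methyl]-5-methyl-7-(phenylsulfonyl)bicyclo[2.2.2]oct-5-en-2-one (major isomer)
Conditions: PhSO2CH=CH2 (3 equiv), BHT, toluene, 110 °C
Reagents that add atoms: phenyl vinyl sulfone, C=CS(=O)(=O)c1ccccc1
Why: Diels–Alder reaction of the o-quinol acetate diene with phenyl vinyl sulfone as an ethylene equivalent should build the bicyclo[2.2.2]octenone with both bridgeheads in fixed relative configuration (racemic); regio- and endo/exo isomers at the sulfonyl and acetoxy carbons converge because both centres are cleared in step 4.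

Step 4
Reactants: 7 rac-3-acetoxy-1,3-bis[(benzyloxy)methyl]-5-methyl-7-(phenylsulfonyl)bicyclo[2.2.2]oct-5-en-2-one
Product: 9 rac-1,3-bis[(benzyloxy)methyl]-5-methylbicyclo[2.2.2]oct-5-en-2-one (C3 epimers), via samarium enolate 8 (not isolated)
Conditions: SmI2, THF, −78 °C; then HMPA, −20 → 0 °C; aq. NH4Cl
Reagents that add atoms: none
Why: SmI2 reduction of the α-acetoxy ketone gives a samarium enolate that masks the carbonyl while SmI2–HMPA effects reductive desulfonylation of the alkyl phenyl sulfone, and protonation on work-up leaves one enolisable C–H at C3 whose configuration does not matter.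

Step 5
Reactants: 9 rac-1,3-bis[(benzyloxy)methyl]-5-methylbicyclo[2.2.2]oct-5-en-2-one; 10 benzyl chloromethyl ether
Product: 12 rac-1,3,3-tris[(benzyloxy)methyl]-5-methylbicyclo[2.2.2]oct-5-en-2-one, via lithium enolate 11 (not isolated)
Conditions: LDA, THF, −78 °C; BnOCH2Cl, −78 → −30 °C
Reagents that add atoms: benzyl chloromethyl ether, ClCOCc1ccccc1
Why: Enolate alkylation: C3 is the only enolisable position (C1 is a bridgehead), so LDA should give a single lithium enolate that is C-alkylated by the chloromethyl ether, and since the two CH2OBn groups are then identical this carbon is not stereogenic.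

Step 6
Reactants: 12 rac-1,3,3-tris[(benzyloxy)methyl]-5-methylbicyclo[2.2.2]oct-5-en-2-one
Product: 13 (1S,4R)-1,3,3-tris[(benzyloxy)methyl]-5-methylbicyclo[2.2.2]oct-5-en-2-one
Conditions: preparative chiral SFC, amylose tris(3,5-dimethylphenylcarbamate), CO2/i-PrOH
Reagents that add atoms: none
Why: Resolution by chromatography on a polysaccharide chiral stationary phase should separate the enantiomers of this rigid, aryl-rich ketone; the (1S,4R) enantiomer is carried on and its assignment would be secured by X-ray analysis of a later crystalline derivative such as iodide 26.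

Step 7
Reactants: 13 (1S,4R)-1,3,3-tris[(benzyloxy)methyl]-5-methylbicyclo[2.2.2]oct-5-en-2-one; 14 vinylmagnesium bromide
Product: 15 (1S,2S,4R)-1,3,3-tris[(benzyloxy)methyl]-2-ethenyl-5-methylbicyclo[2.2.2]oct-5-en-2-ol
Conditions: CH2=CHMgBr, LaCl3·2LiCl, THF, 0 °C → rt; aq. NH4Cl
Reagents that add atoms: vinylmagnesium bromide, C=C[Mg]Br
Why: Grignard 1,2-addition to a non-enolisable ketone should occur from the carbonyl face flanked by the C5=C6 etheno bridge, which is less hindered than the face under the C7–C8 ethano bridge, so the new carbinol centre (2S) carries the vinyl group syn to the alkene.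

Step 8
Reactants: 15 (1S,2S,4R)-1,3,3-tris[(benzyloxy)methyl]-2-ethenyl-5-methylbicyclo[2.2.2]oct-5-en-2-ol
Product: 18 (5R,10S)-17,18,19-tris(benzyloxy)-cis-decal-8(9)-en-3-one [(4aS,8aR)-1,1,6-tris[(benzyloxy)methyl]-4a-methyl-3,4,4a,7,8,8a-hexahydronaphthalen-2(1H)-one], via potassium alkoxide 16 (not isolated), via potassium enolate 17 (not isolated)
Conditions: KH, 18-crown-6, THF, 0 → 40 °C; aq. NH4Cl, −78 °C
Reagents that add atoms: none
Why: Deprotonation gives alkoxide 16, whose C3–C8 bond is weakened by the adjacent O−, so the 1,5-diene C1=C2–C3–C8–C9=C10 should undergo a concerted alkoxide-accelerated [3,3] shift to enolate 17, which is protonated at C2 on work-up. The closest known reaction is the anionic oxy-Cope rearrangement of 2-vinylbicyclo[2.2.2]oct-5-en-2-ols bearing the vinyl group syn to the alkene, which gives cis-fused octalinones. Ring A (C1–C2–C3–C4–C5–C10) closes by C1–C10 bond formation through the boat-like six-centre array enforced by the bicycle, while ring B is the cyclohexene ring of the bicycle, released when C3–C8 breaks. The only new stereocentre, quaternary C10, is set because C1 can reach C10 only on the face that carried the C3–C4 bridge, the same face on which C5 holds C4, so C20 and H5 end up cis and the absolute sense follows from the resolved bridgeheads. The step needs the [3,3] shift to win over C3–C8 heterolysis, [1,3] shift and elimination; the rigid bicycle holds C1 within bonding distance of C10, and the substrate has no enolisable C–H, no leaving group β to the enolate carbon and only ether oxygens, which are too poor as nucleofuges for Grob fragmentation.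

Step 9
Reactants: 18 (5R,10S)-17,18,19-tris(benzyloxy)-cis-decal-8(9)-en-3-one
Product: 19 (2R,4aS,8aR)-1,1,6-tris(hydroxymethyl)-4a-methyl-1,2,3,4,4a,7,8,8a-octahydronaphthalen-2-ol (labdane 3R,5R,10S)
Conditions: Li, NH3(l)/THF, t-BuOH, −78 → −33 °C; NH4Cl
Reagents that add atoms: none
Why: Dissolving-metal reduction should give the thermodynamically preferred equatorial C3 alcohol, which in the favoured ring-A chair (C6 axial, one syn-pentane contact only) is the 3R alcohol cis to H5 and C20, and the same reagent cleaves the three benzyl ethers at the benzylic C–O bond while the isolated C8=C9 alkene and the allylic C17–O bond stay intact.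

Step 10
Reactants: 19 (2R,4aS,8aR)-1,1,6-tris(hydroxymethyl)-4a-methyl-1,2,3,4,4a,7,8,8a-octahydronaphthalen-2-ol; 20 triethyl orthoacetate
Product: 23 ethyl (3R,5R,9R,10S)-3,18,19-(ethylidynetrioxy)-13,14,15,16-tetranorlabd-8(17)-en-12-oate (cis-fused), via cage orthoacetate alcohol 21 (not isolated), via ketene acetal 22 (not isolated)
Conditions: MeC(OEt)3 (6 equiv), EtCO2H (cat.), xylene, 100 → 140 °C, EtOH distilled off
Reagents that add atoms: triethyl orthoacetate, CCOC(C)(OCC)OCC
Why: Orthoester exchange should first tie O3, O18 and O19 into a 2,6,7-trioxabicyclo[2.2.2]octane (possible only with the equatorial C3–O, and locking ring A so that C1 is pseudoaxial on ring B), then the C17 mixed orthoester loses ethanol to the ketene acetal and undergoes Johnson–Claisen [3,3] rearrangement, which forms C9–C11 and moves the alkene to C8=C17 with complete regiocontrol; C11 is delivered axially to the convex face of C9, anti to the C10–C1 bond and cis to C20, setting 9R.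

Step 11
Reactants: 23 ethyl (3R,5R,9R,10S)-3,18,19-(ethylidynetrioxy)-13,14,15,16-tetranorlabd-8(17)-en-12-oate
Product: 24 (3R,5R,9R,10S)-3,18,19-(ethylidynetrioxy)-13,14,15,16-tetranorlabd-8(17)-en-12-ol
Conditions: LiAlH4, THF, 0 °C; Fieser work-up
Reagents that add atoms: none
Why: LiAlH4 reduction of the ester to the primary alcohol should be clean because orthoesters and isolated alkenes are inert to hydride, and no stereocentre is touched.

Step 12
Reactants: 24 (3R,5R,9R,10S)-3,18,19-(ethylidynetrioxy)-13,14,15,16-tetranorlabd-8(17)-en-12-ol; 25 iodine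
Product: 26 (3R,5R,9R,10S)-3,18,19-(ethylidynetrioxy)-12-iodo-13,14,15,16-tetranorlabd-8(17)-ene
Conditions: I2, PPh3, imidazole, CH2Cl2, 0 °C → rt
Reagents that add atoms: iodine, II
Why: Appel-type iodination (Garegg–Samuelsson conditions) should convert the unhindered primary alcohol into the iodide in an imidazole-buffered medium that the orthoester tolerates.

Step 13
Reactants: 27 α-bromo-γ-butyrolactone; 28 thiophenol
Product: 29 rac-3-(phenylsulfanyl)oxolan-2-one
Conditions: PhSH, Et3N, CH2Cl2, 0 °C → rt
Reagents that add atoms: thiophenol, Sc1ccccc1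
Why: SN2 displacement of the α-bromolactone by thiophenolate should give the sulfide lactone, a standard α-anion equivalent of a butenolide; its stereocentre is irrelevant.

Step 14
Reactants: 26 (3R,5R,9R,10S)-3,18,19-(ethylidynetrioxy)-12-iodo-13,14,15,16-tetranorlabd-8(17)-ene; 29 rac-3-(phenylsulfanyl)oxolan-2-one
Product: 31 (3R,5R,9R,10S)-3,18,19-(ethylidynetrioxy)-13-(phenylsulfanyl)labd-8(17)-en-16,15-olide (C13 epimers), via lactone lithium enolate 30 (not isolated)
Conditions: LDA, THF, −78 °C; then 26, HMPA, −78 °C → rt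
Reagents that add atoms: none
Why: Alkylation of the sulfur-stabilised lactone enolate with the primary iodide should form the C12–C13 bond; C13 forms as an epimer mixture that is removed in step 15.

Step 15
Reactants: 31 (3R,5R,9R,10S)-3,18,19-(ethylidynetrioxy)-13-(phenylsulfanyl)labd-8(17)-en-16,15-olide
Product: 33 (3R,5R,9R,10S)-3,18,19-(ethylidynetrioxy)labda-8(17),13-dien-16,15-olide, via sulfoxide 32 (not isolated)
Conditions: m-CPBA (1.0 equiv), NaHCO3, CH2Cl2, −78 → 0 °C; then toluene, CaCO3, 110 °C
Reagents that add atoms: none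
Why: Sulfide oxidation is much faster than epoxidation of the 1,1-disubstituted alkene at low temperature, and thermal sulfoxide syn-elimination toward the ring C14–H should give the endocyclic α-alkylbutenolide.

Step 16
Reactants: 33 (3R,5R,9R,10S)-3,18,19-(ethylidynetrioxy)labda-8(17),13-dien-16,15-olide
Product: 36 3-{2-[(1R,4aR,6R,8aS)-6-hydroxy-5,5-bis(hydroxymethyl)-8a-methyl-2-methylidenedecahydronaphthalen-1-yl]ethyl}furan-2(5H)-one (CNP0146463.1), via monoacetate 34 (not isolated), via seco carboxylate 35 (not isolated)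
Conditions: 0.5 M HCl, THF/H2O, rt; LiOH, 0 °C; then HCl to pH 2
Reagents that add atoms: none
Why: Aqueous acid should open the orthoacetate to a monoacetate, brief saponification removes the acetyl group (the lactone opens to the Z-hydroxy carboxylate), and acidification relactonises, so no stereocentre is affected.

**Compound list**

1 | 2,6-bis(hydroxymethyl)-4-methylphenol | Cc1cc(CO)c(O)c(CO)c1 | starting material
2 | benzyl alcohol | OCc1ccccc1 | starting material
3 | 2,6-bis[(benzyloxy)methyl]-4-methylphenol | Cc1cc(COCc2ccccc2)c(O)c(COCc2ccccc2)c1 | intermediate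
4 | lead tetraacetate | CC(=O)O[Pb](OC(C)=O)(OC(C)=O)OC(C)=O | starting material
5 | rac-6-acetoxy-2,6-bis[(benzyloxy)methyl]-4-methylcyclohexa-2,4-dien-1-one (racemate, one enantiomer drawn) | CC(=O)O[C@]1(COCc2ccccc2)C=C(C)C=C(COCc2ccccc2)C1=O | intermediate
6 | phenyl vinyl sulfone | C=CS(=O)(=O)c1ccccc1 | starting material
7 | rac-3-acetoxy-1,3-bis[(benzyloxy)methyl]-5-methyl-7-(phenylsulfonyl)bicyclo[2.2.2]oct-5-en-2-one (racemate; major isomer: sulfonyl syn to C5=C6, acetoxy syn to C7–C8) | c1ccccc1COC[C@]23[C@H](S(=O)(=O)c4ccccc4)C[C@H](C(C)=C2)[C@](OC(C)=O)(COCc2ccccc2)C3=O | intermediate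
8 | samarium(III) enolate of the deacetoxylated 7-sulfonyl ketone (racemate) | c1ccccc1COC[C@]23[C@H](S(=O)(=O)c4ccccc4)C[C@H](C(C)=C2)C(COCc2ccccc2)=C3O[Sm](I)I | intermediate
9 | rac-1,3-bis[(benzyloxy)methyl]-5-methylbicyclo[2.2.2]oct-5-en-2-one (racemate; C3 epimers, one drawn) | c1ccccc1COC[C@]23CC[C@H](C(C)=C2)[C@@H](COCc2ccccc2)C3=O | intermediate
10 | benzyl chloromethyl ether | ClCOCc1ccccc1 | starting material
11 | lithium enolate of 9 (racemate) | c1ccccc1COC[C@]23CC[C@H](C(C)=C2)C(COCc2ccccc2)=C3O[Li] | intermediate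
12 | rac-1,3,3-tris[(benzyloxy)methyl]-5-methylbicyclo[2.2.2]oct-5-en-2-one (racemate, enantiomer of the target series drawn) | c1ccccc1COC[C@]23CC[C@H](C(C)=C2)C(COCc2ccccc2)(COCc2ccccc2)C3=O | intermediate
13 | (1S,4R)-1,3,3-tris[(benzyloxy)methyl]-5-methylbicyclo[2.2.2]oct-5-en-2-one (single enantiomer) | c1ccccc1COC[C@]23CC[C@H](C(C)=C2)C(COCc2ccccc2)(COCc2ccccc2)C3=O | intermediate
14 | vinylmagnesium bromide | C=C[Mg]Br | starting material
15 | (1S,2S,4R)-1,3,3-tris[(benzyloxy)methyl]-2-ethenyl-5-methylbicyclo[2.2.2]oct-5-en-2-ol (vinyl syn to C5=C6) | c1ccccc1COC[C@]23CC[C@H](C(C)=C2)C(COCc2ccccc2)(COCc2ccccc2)[C@]3(O)C=C | intermediate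
16 | potassium alkoxide of 15 | c1ccccc1COC[C@]23CC[C@H](C(C)=C2)C(COCc2ccccc2)(COCc2ccccc2)[C@]3(O[K])C=C | intermediate
17 | potassium C2=C3 enolate of 18 | c1ccccc1COCC=2CC[C@H]3C(COCc4ccccc4)(COCc4ccccc4)C(O[K])=CC[C@@]3(C)C=2 | intermediate
18 | (4aS,8aR)-1,1,6-tris[(benzyloxy)methyl]-4a-methyl-3,4,4a,7,8,8a-hexahydronaphthalen-2(1H)-one (cis-fused; labdane 5R,10S) | c1ccccc1COCC=2CC[C@H]3C(COCc4ccccc4)(COCc4ccccc4)C(=O)CC[C@@]3(C)C=2 | intermediate
19 | (2R,4aS,8aR)-1,1,6-tris(hydroxymethyl)-4a-methyl-1,2,3,4,4a,7,8,8a-octahydronaphthalen-2-ol (labdane 3R,5R,10S; 3-OH cis to H5 and C20) | OCC=1CC[C@H]2C(CO)(CO)[C@H](O)CC[C@@]2(C)C=1 | intermediate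
20 | triethyl orthoacetate | CCOC(C)(OCC)OCC | starting material
21 | 3,18,19-orthoacetate of 19 with free C17–OH (O3, O18 and O19 on one C–CH3: 1-methyl-2,6,7-trioxabicyclo[2.2.2]octane cage) | OCC=1CC[C@H]2C34COC(C)(OC3)O[C@@H]4CC[C@@]2(C)C=1 | intermediate
22 | 17-O-(1-ethoxyethenyl) ketene acetal of 21 | C=C(OCC)OCC=1CC[C@H]2C34COC(C)(OC3)O[C@@H]4CC[C@@]2(C)C=1 | intermediate
23 | ethyl (3R,5R,9R,10S)-3,18,19-(ethylidynetrioxy)-13,14,15,16-tetranorlabd-8(17)-en-12-oate (9-CH2CO2Et cis to C20) | C=C1CC[C@H]2C34COC(C)(OC3)O[C@@H]4CC[C@@]2(C)[C@@H]1CC(=O)OCC | intermediate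
24 | (3R,5R,9R,10S)-3,18,19-(ethylidynetrioxy)-13,14,15,16-tetranorlabd-8(17)-en-12-ol | C=C1CC[C@H]2C34COC(C)(OC3)O[C@@H]4CC[C@@]2(C)[C@@H]1CCO | intermediate
25 | iodine | II | starting material
26 | (3R,5R,9R,10S)-3,18,19-(ethylidynetrioxy)-12-iodo-13,14,15,16-tetranorlabd-8(17)-ene | C=C1CC[C@H]2C34COC(C)(OC3)O[C@@H]4CC[C@@]2(C)[C@@H]1CCI | intermediate
27 | α-bromo-γ-butyrolactone (racemic) | BrC1CCOC1=O | starting material
28 | thiophenol | Sc1ccccc1 | starting material
29 | rac-3-(phenylsulfanyl)oxolan-2-one | O=C1OCCC1Sc1ccccc1 | intermediate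
30 | lithium enolate of 29 | [Li]OC1=C(Sc2ccccc2)CCO1 | intermediate
31 | (3R,5R,9R,10S)-3,18,19-(ethylidynetrioxy)-13-(phenylsulfanyl)labd-8(17)-en-16,15-olide (C13 epimers) | C=C1CC[C@H]2C34COC(C)(OC3)O[C@@H]4CC[C@@]2(C)[C@@H]1CCC1(Sc2ccccc2)CCOC1=O | intermediate
32 | sulfoxide of 31 (S and C13 epimers) | C=C1CC[C@H]2C34COC(C)(OC3)O[C@@H]4CC[C@@]2(C)[C@@H]1CCC1(S(=O)c2ccccc2)CCOC1=O | intermediate
33 | (3R,5R,9R,10S)-3,18,19-(ethylidynetrioxy)labda-8(17),13-dien-16,15-olide | C=C1CC[C@H]2C34COC(C)(OC3)O[C@@H]4CC[C@@]2(C)[C@@H]1CCC1=CCOC1=O | intermediate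
34 | monoacetate of 36 (primary acetate drawn, regioisomers interconvert, C4 unspecified) | C=C1CC[C@H]2C(CO)(COC(C)=O)[C@H](O)CC[C@@]2(C)[C@@H]1CCC1=CCOC1=O | intermediate
35 | lithium (Z)-4-hydroxy-2-alkylbut-2-enoate from lactone opening of 36 | C=C1CC[C@H]2C(CO)(CO)[C@H](O)CC[C@@]2(C)[C@@H]1CC/C(C(=O)[O-])=C/CO.[Li+] | intermediate
36 | 3-{2-[(1R,4aR,6R,8aS)-6-hydroxy-5,5-bis(hydroxymethyl)-8a-methyl-2-methylidenedecahydronaphthalen-1-yl]ethyl}furan-2(5H)-one (labdane 3R,5R,9R,10S; CNP0146463.1) | C=C1CC[C@H]2C(CO)(CO)[C@H](O)CC[C@@]2(C)[C@@H]1CCC1=CCOC1=O | target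

**Step count and risks**

Total step count: 16. Longest linear sequence: 15 steps (steps 1–12 and 14–16; step 13 is a one-step branch).

Steps most likely to fail:

1. Step 8 (key step). The bond-forming alkene terminus C10 is methyl-substituted, so the [3,3] shift may be slow and the alkoxide may instead fragment by C3–C8 heterolysis without C1–C10 bond formation. The fallback sets out from 15 and runs the same shift without an anion. Silylation (TMSOTf, 2,6-lutidine, CH2Cl2) would give the trimethylsilyl ether of 15, F1. Thermolysis as a siloxy-Cope rearrangement (decalin, 220 °C, sealed base-washed tube) would give the trimethylsilyl enol ether of 18, F2. Hydrolysis (1 M HCl, THF) comes back to the route at 18.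

2. Step 10. At 140 °C under acid the allylic mixed orthoester may ionise, or the face selectivity at C9 may erode. The fallback sets out from 19 and separates cage formation from the rearrangement. Compound 21 would be formed and isolated at room temperature (MeC(OEt)3 1.2 equiv, CSA cat., CH2Cl2, Et3N quench), then acetylated (Ac2O, pyridine, DMAP) to the 17-O-acetyl derivative of 21, F5. Ireland–Claisen rearrangement (LDA, TMSCl, THF, −78 °C → rt) forms the same C9–C11 bond through the silyl ketene acetal at or below room temperature and would give the trimethylsilyl ester of the C12 acid, F6. Adding LiAlH4 directly to F6 comes back to the route at 24.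

3. Step 9. Protonation at C3 may not reach thermodynamic control (3-epimer mixture), or the reducing medium may cleave the allylic C17–O bond. The fallback sets out from 18 and separates the two tasks. NaBH4 in MeOH should give chiefly the axial 3S alcohol tribenzyl ether, F3, by hydride attack from the convex face. Hydrogen-transfer equilibration (Al(Oi-Pr)3, i-PrOH, trace acetone, reflux; Meerwein–Ponndorf–Verley/Oppenauer) would convert it into the equatorial 3R alcohol tribenzyl ether, F4. Debenzylation with lithium 4,4′-di-tert-butylbiphenylide (THF, −78 °C) comes back to the route at 19.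

Further compounds
F1 | step 8 | trimethylsilyl ether of 15 | c1ccccc1COC[C@]23CC[C@H](C(C)=C2)C(COCc2ccccc2)(COCc2ccccc2)[C@]3(O[Si](C)(C)C)C=C
F2 | step 8 | trimethylsilyl enol ether of 18 (C2=C3) | c1ccccc1COCC=2CC[C@H]3C(COCc4ccccc4)(COCc4ccccc4)C(O[Si](C)(C)C)=CC[C@@]3(C)C=2
F3 | step 9 | (3S,5R,10S)-17,18,19-tris(benzyloxy)-cis-decal-8(9)-en-3-ol (axial alcohol) | c1ccccc1COCC=2CC[C@H]3C(COCc4ccccc4)(COCc4ccccc4)[C@@H](O)CC[C@@]3(C)C=2
F4 | step 9 | (3R,5R,10S)-17,18,19-tris(benzyloxy)-cis-decal-8(9)-en-3-ol (equatorial alcohol) | c1ccccc1COCC=2CC[C@H]3C(COCc4ccccc4)(COCc4ccccc4)[C@H](O)CC[C@@]3(C)C=2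
F5 | step 10 | 17-O-acetyl derivative of 21 | CC(=O)OCC=1CC[C@H]2C34COC(C)(OC3)O[C@@H]4CC[C@@]2(C)C=1
F6 | step 10 | trimethylsilyl (3R,5R,9R,10S)-3,18,19-(ethylidynetrioxy)-13,14,15,16-tetranorlabd-8(17)-en-12-oate | C=C1CC[C@H]2C34COC(C)(OC3)O[C@@H]4CC[C@@]2(C)[C@@H]1CC(=O)O[Si](C)(C)C
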